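**Plan**
Ring numbering: C1 (CH–O-isovaleryl), C2 (C=O), C3 (C(OH)CH3), C4 (CHOH), C5 (CH2), C6 (CH carrying the side chain).
Feature: C1–C4 are four contiguous oxygen-bearing carbons with the C1–O and C4–O bonds cis, and C5–C6 is a two-carbon unit with one substituent. This is the imprint of a 1,4-dioxygenated 2-methylbuta-1,3-diene on a dienophile; the C2=C3 double bond left in the adduct is the precursor of the ketone/tertiary alcohol pair.
Retrosynthesis cuts, in order: the C–OOH bond (Schenck ene reaction), the side-chain C(=CH2)–C(=O) bond (alkenyl triflate + aldehyde), the C2/C3 oxygens (back to an alkene), then the ring bonds C4–C5 and C1–C6 in one [4+2] step with a temporary formyl group on C5.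
Forward: diene 3 (two steps from prenyl isovalerate) and (2E)-4-oxopent-2-enal (from 2-methylfuran) close the only ring. The formyl helper is then oxidised and decarboxylated away, the acetyl group becomes an enol triflate, the ring alkene is dihydroxylated, and the side chain is completed by Nozaki–Hiyama–Kishi coupling, oxidation, desilylation and photooxygenation.
Stereochemistry: C1, C4 and C6 come from the cycloaddition (E,E-diene gives cis oxygens, endo iminium puts the C6 acetyl trans, the chiral amine sets the absolute sense). C3 comes from OsO4 attack anti to both allylic oxygens; C1 keeps its stable equatorial configuration once C2 is a ketone.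

Key step: step 4

**Route**

Step 1
Reactants: 1 3-methylbut-2-en-1-yl 3-methylbutanoate (prenyl isovalerate)
Product: 2 (2E)-3-methyl-4-oxobut-2-en-1-yl 3-methylbutanoate
Conditions: SeO2 (1.1 equiv), 1,4-dioxane, 80 °C
Reagents that add atoms: selenium dioxide, O=[Se]=O
Why: Riley (SeO2) allylic oxidation attacks the (E)-methyl group of the trisubstituted alkene, as with other prenyl esters, and should give the (E)-enal with the ester untouched.

Step 2
Reactants: 2 (2E)-3-methyl-4-oxobut-2-en-1-yl 3-methylbutanoate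
Product: 3 (1E,3E)-4-[(tert-butyldimethylsilyl)oxy]-3-methylbuta-1,3-dien-1-yl 3-methylbutanoate
Conditions: TBSOTf, Et3N, Et2O, 0 °C
Reagents that add atoms: tert-butyldimethylsilyl trifluoromethanesulfonate, CC(C)(C)[Si](C)(C)OS(=O)(=O)C(F)(F)F
Why: Soft enolization (O-silylation of the enal and loss of one of the only γ-hydrogens, those of the CH2O-acyl group) should give the silyl dienol ether; the s-trans enal leads to the (E)-silyloxy terminus and the less crowded (E)-enol ester is expected to predominate, while any Z isomer is a poor diene and is left behind in step 4.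

Step 3
Reactants: 4 2-methylfuran
Product: 6 (2E)-4-oxopent-2-enal, via (2Z)-4-oxopent-2-enal 5 (not isolated)
Conditions: NBS, NaHCO3, acetone/H2O, −15 °C; then pyridine (cat.), rt
Reagents that add atoms: water, O
Why: Oxidative ring opening of the furan (bromination, capture of water, collapse of the 2,5-dihydrofuran) gives the cis-enedicarbonyl compound, which pyridine isomerizes to the more stable trans isomer by reversible conjugate addition.

Step 4
Reactants: 3 (1E,3E)-4-[(tert-butyldimethylsilyl)oxy]-3-methylbuta-1,3-dien-1-yl 3-methylbutanoate (1.5 equiv); 6 (2E)-4-oxopent-2-enal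
Product: 8 (1R,4R,5R,6R)-6-acetyl-4-[(tert-butyldimethylsilyl)oxy]-5-formyl-3-methylcyclohex-2-en-1-yl 3-methylbutanoate, via iminium ion 7 (not isolated)
Conditions: (5S)-5-benzyl-2,2,3-trimethylimidazolidin-4-one trifluoroacetate (20 mol%), CH3CN/H2O (19:1), −20 °C
Reagents that add atoms: none
Why: Iminium-catalysed Diels–Alder reaction, closest to the known imidazolidinone-catalysed cycloadditions of enals with 1-acetoxy- and 1-alkoxybutadienes: the amine condenses only with the aldehyde of 6, and the electron-poor iminium ion 7 is attacked at its β-carbon (the acetyl-bearing carbon) by the ester-bearing terminus of 3, which is the nucleophilic end because the silyloxy group at the other terminus is by far the stronger donor. The cyclohexene ring closes in a suprafacial [4+2] mode (concerted but asynchronous; a stepwise Mukaiyama–Michael addition followed by 6-ring closure of the enamine onto the silyloxocarbenium ion would give the same ring). The (E,E) geometry of 3 sets the two C–O bonds cis (C1 and C4), the endo position of the activated iminium group puts the formyl group cis and the acetyl group trans to both oxygens (C6), and the benzyl group of the (5S)-catalyst shields one face of the (E)-iminium ion so that, by analogy with cinnamaldehyde, the Si face of the α-carbon should react and fix the absolute configuration. The step needs regioselectivity (secured by iminium versus ketone activation in 6 and by silyl enol ether versus enol ester donation in 3), endo selectivity of the formyl-bearing carbon (secured by placing the activation on that carbon) and facial selectivity (catalyst); the configuration of the formyl-bearing carbon C5 is immaterial because it becomes CH2.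

Step 5
Reactants: 8 (1R,4R,5R,6R)-6-acetyl-4-[(tert-butyldimethylsilyl)oxy]-5-formyl-3-methylcyclohex-2-en-1-yl 3-methylbutanoate
Product: 9 (1R,2R,5R,6R)-6-acetyl-2-[(tert-butyldimethylsilyl)oxy]-3-methyl-5-[(3-methylbutanoyl)oxy]cyclohex-3-ene-1-carboxylic acid
Conditions: NaClO2, NaH2PO4, 2-methylbut-2-ene, t-BuOH/H2O, 0 °C to rt
Reagents that add atoms: sodium chlorite, [Na+].[O-]Cl=O
Why: Pinnick oxidation converts the aldehyde into the acid under buffered, weakly acidic conditions that should spare the silyl ether, the ring alkene (hypochlorite is trapped by 2-methylbut-2-ene) and the base-labile β-acyloxy ketone.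

Step 6
Reactants: 9 (1R,2R,5R,6R)-6-acetyl-2-[(tert-butyldimethylsilyl)oxy]-3-methyl-5-[(3-methylbutanoyl)oxy]cyclohex-3-ene-1-carboxylic acid
Product: 10 (1R,4R,6R)-6-acetyl-4-[(tert-butyldimethylsilyl)oxy]-3-methylcyclohex-2-en-1-yl 3-methylbutanoate
Conditions: 9-mesityl-10-phenylacridinium tetrafluoroborate (cat.), PhSSPh (cat.), i-Pr2NEt (cat.), CF3CH2OH, blue LEDs, rt
Reagents that add atoms: none
Why: Photoredox hydrodecarboxylation: the excited acridinium oxidises the carboxylate, CO2 is lost and the secondary radical takes a hydrogen atom from thiophenol (formed from the disulfide), which removes the helper carbon and erases its stereocentre, leaving C5 as CH2.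

Step 7
Reactants: 10 (1R,4R,6R)-6-acetyl-4-[(tert-butyldimethylsilyl)oxy]-3-methylcyclohex-2-en-1-yl 3-methylbutanoate
Product: 11 (1R,4R,6R)-4-[(tert-butyldimethylsilyl)oxy]-3-methyl-6-{1-[(trifluoromethanesulfonyl)oxy]ethenyl}cyclohex-2-en-1-yl 3-methylbutanoate
Conditions: KN(SiMe3)2 added to 10 and PhNTf2, THF, −78 °C
Reagents that add atoms: N-phenylbis(trifluoromethanesulfonimide), O=S(=O)(N(c1ccccc1)S(=O)(=O)C(F)(F)F)C(F)(F)F
Why: Kinetic deprotonation of the methyl ketone at the methyl group and immediate O-sulfonylation of the terminal enolate (enol triflate formation) should outrun formation of the ring-side enolate, the only one that could expel the β-ester, so C6 is not touched.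

Step 8
Reactants: 11 (1R,4R,6R)-4-[(tert-butyldimethylsilyl)oxy]-3-methyl-6-{1-[(trifluoromethanesulfonyl)oxy]ethenyl}cyclohex-2-en-1-yl 3-methylbutanoate
Product: 12 (1S,2R,3R,4R,6R)-4-[(tert-butyldimethylsilyl)oxy]-2,3-dihydroxy-3-methyl-6-{1-[(trifluoromethanesulfonyl)oxy]ethenyl}cyclohexyl 3-methylbutanoate
Conditions: OsO4 (cat.), N-methylmorpholine N-oxide, acetone/H2O, rt
Reagents that add atoms: osmium tetroxide, O=[Os](=O)(=O)=O (transfers both oxygen atoms); N-methylmorpholine N-oxide, C[N+]1([O-])CCOCC1, and water, O (net oxygen sources)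
Why: Catalytic OsO4 cis-dihydroxylation ([3+2] addition) of the only electron-rich alkene (the enol triflate is deactivated) should occur anti to the two allylic C–O bonds, which sets the tertiary carbinol C3 (OH trans to the silyloxy group) and a secondary carbinol at C2 that is oxidised in step 11.

Step 9
Reactants: 13 4-methylpent-3-en-1-ol
Product: 14 4-methylpent-3-enal
Conditions: IBX, EtOAc, 75 °C; filtered solution used directly
Reagents that add atoms: none
Why: IBX oxidation of the primary alcohol under neutral conditions should give the aldehyde without moving the β,γ-double bond into conjugation.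

Step 10
Reactants: 12 (1S,2R,3R,4R,6R)-4-[(tert-butyldimethylsilyl)oxy]-2,3-dihydroxy-3-methyl-6-{1-[(trifluoromethanesulfonyl)oxy]ethenyl}cyclohexyl 3-methylbutanoate; 14 4-methylpent-3-enal
Product: 15 (1S,2R,3R,4R,6S)-4-[(tert-butyldimethylsilyl)oxy]-2,3-dihydroxy-6-(3-hydroxy-6-methylhepta-1,5-dien-2-yl)-3-methylcyclohexyl 3-methylbutanoate (both epimers at the side-chain carbinol)
Conditions: CrCl2 (excess), NiCl2 (cat.), DMF, rt
Reagents that add atoms: none
Why: Nozaki–Hiyama–Kishi coupling: zerovalent nickel inserts into the alkenyl triflate, transmetalation gives an alkenylchromium species that adds only to the aldehyde and tolerates the free diol, the ester and the silyl ether; the new carbinol centre is formed without control and is removed in step 11.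

Step 11
Reactants: 15 (1S,2R,3R,4R,6S)-4-[(tert-butyldimethylsilyl)oxy]-2,3-dihydroxy-6-(3-hydroxy-6-methylhepta-1,5-dien-2-yl)-3-methylcyclohexyl 3-methylbutanoate
Product: 16 (1S,3S,4R,6S)-4-[(tert-butyldimethylsilyl)oxy]-3-hydroxy-3-methyl-6-(6-methyl-3-oxohepta-1,5-dien-2-yl)-2-oxocyclohexyl 3-methylbutanoate
Conditions: IBX (excess), DMSO, rt
Reagents that add atoms: none
Why: IBX oxidation should convert both secondary alcohols into ketones without cleaving the tertiary/secondary 1,2-diol and, being neutral, without conjugating the β,γ-unsaturated ketone; C1, now α to the ketone, already has the more stable equatorial configuration trans to C6.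

Step 12
Reactants: 16 (1S,3S,4R,6S)-4-[(tert-butyldimethylsilyl)oxy]-3-hydroxy-3-methyl-6-(6-methyl-3-oxohepta-1,5-dien-2-yl)-2-oxocyclohexyl 3-methylbutanoate
Product: 17 (1S,3S,4R,6S)-3,4-dihydroxy-3-methyl-6-(6-methyl-3-oxohepta-1,5-dien-2-yl)-2-oxocyclohexyl 3-methylbutanoate
Conditions: HF·pyridine, pyridine, THF, 0 °C to rt
Reagents that add atoms: none
Why: Fluoride-mediated desilylation under buffered, non-basic conditions should free the C4 alcohol without retro-aldol cleavage, acyl migration or attack on the enone.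

Step 13
Reactants: 17 (1S,3S,4R,6S)-3,4-dihydroxy-3-methyl-6-(6-methyl-3-oxohepta-1,5-dien-2-yl)-2-oxocyclohexyl 3-methylbutanoate
Product: 18 (1S,3S,4R,6S)-6-[(4E)-6-hydroperoxy-6-methyl-3-oxohepta-1,4-dien-2-yl]-3,4-dihydroxy-3-methyl-2-oxocyclohexyl 3-methylbutanoate
Conditions: O2, tetraphenylporphyrin (cat.), visible light, CH2Cl2, 0 °C
Reagents that add atoms: oxygen, O=O
Why: Schenck ene reaction of singlet oxygen with the trisubstituted alkene (the enone C=CH2 is inert): abstraction of the doubly activated CH2 hydrogen between carbonyl and alkene should place the O–O bond on the tertiary carbon and move the double bond into (E)-conjugation with the ketone, with no ring stereocentre affected.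

**Compound list**
1 | 3-methylbut-2-en-1-yl 3-methylbutanoate | CC(C)CC(=O)OCC=C(C)C | starting material
2 | (2E)-3-methyl-4-oxobut-2-en-1-yl 3-methylbutanoate | CC(C)CC(=O)OC/C=C(\C)C=O | intermediate
3 | (1E,3E)-4-[(tert-butyldimethylsilyl)oxy]-3-methylbuta-1,3-dien-1-yl 3-methylbutanoate | CC(C)CC(=O)O/C=C/C(C)=C/O[Si](C)(C)C(C)(C)C | intermediate
4 | 2-methylfuran | Cc1ccco1 | starting material
5 | (2Z)-4-oxopent-2-enal | CC(=O)/C=C\C=O | intermediate
6 | (2E)-4-oxopent-2-enal | CC(=O)/C=C/C=O | intermediate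
7 | (5S)-5-benzyl-2,2,3-trimethyl-4-oxo-1-[(2E)-4-oxopent-2-en-1-ylidene]imidazolidin-1-ium trifluoroacetate (iminium ion) | CC(=O)/C=C/C=[N+]1C(C)(C)N(C)C(=O)[C@@H]1Cc1ccccc1.[O-]C(=O)C(F)(F)F | intermediate
8 | (1R,4R,5R,6R)-6-acetyl-4-[(tert-butyldimethylsilyl)oxy]-5-formyl-3-methylcyclohex-2-en-1-yl 3-methylbutanoate | CC(=O)[C@@H]1[C@@H](C=O)[C@@H](O[Si](C)(C)C(C)(C)C)C(C)=C[C@H]1OC(=O)CC(C)C | intermediate
9 | (1R,2R,5R,6R)-6-acetyl-2-[(tert-butyldimethylsilyl)oxy]-3-methyl-5-[(3-methylbutanoyl)oxy]cyclohex-3-ene-1-carboxylic acid | CC(=O)[C@@H]1[C@@H](C(=O)O)[C@@H](O[Si](C)(C)C(C)(C)C)C(C)=C[C@H]1OC(=O)CC(C)C | intermediate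
10 | (1R,4R,6R)-6-acetyl-4-[(tert-butyldimethylsilyl)oxy]-3-methylcyclohex-2-en-1-yl 3-methylbutanoate | CC(=O)[C@@H]1C[C@@H](O[Si](C)(C)C(C)(C)C)C(C)=C[C@H]1OC(=O)CC(C)C | intermediate
11 | (1R,4R,6R)-4-[(tert-butyldimethylsilyl)oxy]-3-methyl-6-{1-[(trifluoromethanesulfonyl)oxy]ethenyl}cyclohex-2-en-1-yl 3-methylbutanoate | C=C(OS(=O)(=O)C(F)(F)F)[C@@H]1C[C@@H](O[Si](C)(C)C(C)(C)C)C(C)=C[C@H]1OC(=O)CC(C)C | intermediate
12 | (1S,2R,3R,4R,6R)-4-[(tert-butyldimethylsilyl)oxy]-2,3-dihydroxy-3-methyl-6-{1-[(trifluoromethanesulfonyl)oxy]ethenyl}cyclohexyl 3-methylbutanoate | C=C(OS(=O)(=O)C(F)(F)F)[C@@H]1C[C@@H](O[Si](C)(C)C(C)(C)C)[C@](C)(O)[C@H](O)[C@H]1OC(=O)CC(C)C | intermediate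
13 | 4-methylpent-3-en-1-ol | CC(C)=CCCO | starting material
14 | 4-methylpent-3-enal | CC(C)=CCC=O | intermediate
15 | (1S,2R,3R,4R,6S)-4-[(tert-butyldimethylsilyl)oxy]-2,3-dihydroxy-6-(3-hydroxy-6-methylhepta-1,5-dien-2-yl)-3-methylcyclohexyl 3-methylbutanoate | CC(C)=CCC(O)C(=C)[C@@H]1C[C@@H](O[Si](C)(C)C(C)(C)C)[C@](C)(O)[C@H](O)[C@H]1OC(=O)CC(C)C | intermediate
16 | (1S,3S,4R,6S)-4-[(tert-butyldimethylsilyl)oxy]-3-hydroxy-3-methyl-6-(6-methyl-3-oxohepta-1,5-dien-2-yl)-2-oxocyclohexyl 3-methylbutanoate | CC(C)=CCC(=O)C(=C)[C@@H]1C[C@@H](O[Si](C)(C)C(C)(C)C)[C@](C)(O)C(=O)[C@H]1OC(=O)CC(C)C | intermediate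
17 | (1S,3S,4R,6S)-3,4-dihydroxy-3-methyl-6-(6-methyl-3-oxohepta-1,5-dien-2-yl)-2-oxocyclohexyl 3-methylbutanoate | CC(C)=CCC(=O)C(=C)[C@@H]1C[C@@H](O)[C@](C)(O)C(=O)[C@H]1OC(=O)CC(C)C | intermediate
18 | (1S,3S,4R,6S)-6-[(4E)-6-hydroperoxy-6-methyl-3-oxohepta-1,4-dien-2-yl]-3,4-dihydroxy-3-methyl-2-oxocyclohexyl 3-methylbutanoate | C=C(C(=O)/C=C/C(C)(C)OO)[C@@H]1C[C@@H](O)[C@](C)(O)C(=O)[C@H]1OC(=O)CC(C)C | target

**Count and risks**
Total steps: 13. Longest linear sequence: 11 steps (1 → 2 → 3 → 8 → 9 → 10 → 11 → 12 → 15 → 16 → 17 → 18).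

Steps most likely to fail:

1. Step 4. What may go wrong: hydrolysis of the silyl dienol ether in the wet acidic medium before it reacts, loss of endo preference because the acetyl group competes for the endo position, or erosion of facial control by an uncatalysed background cycloaddition. Fallback, from 3 back to 9: the aldehyde is replaced by a chelating imide. 3-[(2E)-4-oxopent-2-enoyl]-1,3-oxazolidin-2-one F1 is made from commercial (2E)-4-oxopent-2-enoic acid (pivaloyl chloride, Et3N; then 1,3-oxazolidin-2-one, LiCl). It reacts with 3 under anhydrous conditions with the square-planar complex of Cu(SbF6)2 and a 2,2′-(propane-2,2-diyl)bis(4-tert-butyl-4,5-dihydro-1,3-oxazole) ligand (CH2Cl2, −78 °C). The ligand enantiomer is chosen by the chelate model; (R,R) is expected. Two-point binding activates only the imide carbonyl, so regiochemistry and endo preference are as in step 4, and the product is (1R,4R,5R,6R)-6-acetyl-4-[(tert-butyldimethylsilyl)oxy]-3-methyl-5-(2-oxo-1,3-oxazolidine-3-carbonyl)cyclohex-2-en-1-yl 3-methylbutanoate F2. Yb(OTf)3 in methanol exchanges the oxazolidinone for methoxide without base to give methyl (1R,2R,5R,6R)-6-acetyl-2-[(tert-butyldimethylsilyl)oxy]-3-methyl-5-[(3-methylbutanoyl)oxy]cyclohex-3-ene-1-carboxylate F3. Me3SnOH (1,2-dichloroethane, 70 °C) then cleaves the methyl ester selectively to acid 9.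

2. Step 6. What may go wrong: single-electron oxidation of the ring alkene competing with that of the carboxylate (leading to lactonisation), or slow hydrogen-atom transfer to the hindered radical. Fallback, from 8 back to 10, bypassing 9: Tsuji–Wilkinson decarbonylation of the aldehyde with stoichiometric RhCl(PPh3)3 in toluene at 110 °C (insertion of monovalent rhodium into the formyl C–H bond, extrusion of CO, C–H reductive elimination). This fallback makes no new compound (F0).

3. Step 13. What may go wrong: hydrogen abstraction from the cis-methyl group instead of the CH2 group, which gives the secondary hydroperoxide, and loss of the hydroperoxide on purification. Fallback, from 12 back to 18: the peroxide is brought in ready-made.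
   - Nozaki–Hiyama–Kishi coupling of 12 with commercial diethyl (2-oxoethyl)phosphonate gives (1S,2R,3R,4R,6S)-4-[(tert-butyldimethylsilyl)oxy]-6-[4-(diethoxyphosphoryl)-3-hydroxybut-1-en-2-yl]-2,3-dihydroxy-3-methylcyclohexyl 3-methylbutanoate F4.
   - IBX in DMSO gives the β-ketophosphonate (1S,3S,4R,6S)-4-[(tert-butyldimethylsilyl)oxy]-6-[4-(diethoxyphosphoryl)-3-oxobut-1-en-2-yl]-3-hydroxy-3-methyl-2-oxocyclohexyl 3-methylbutanoate F5.
   - Horner–Wadsworth–Emmons reaction (LiCl, i-Pr2NEt, CH3CN) with 2-methyl-2-[(trimethylsilyl)peroxy]propanal F6 gives the (E)-enone (1S,3S,4R,6S)-4-[(tert-butyldimethylsilyl)oxy]-3-hydroxy-3-methyl-6-{(4E)-6-methyl-3-oxo-6-[(trimethylsilyl)peroxy]hepta-1,4-dien-2-yl}-2-oxocyclohexyl 3-methylbutanoate F7. F6 comes from commercial 2-methyl-1-(trimethylsilyloxy)prop-1-ene by the silatropic ene reaction with singlet oxygen.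
   - HF·pyridine removes both silyl groups to give 18.

**Further compounds**
F1 | step 4 | 3-[(2E)-4-oxopent-2-enoyl]-1,3-oxazolidin-2-one | CC(=O)/C=C/C(=O)N1CCOC1=O
F2 | step 4 | (1R,4R,5R,6R)-6-acetyl-4-[(tert-butyldimethylsilyl)oxy]-3-methyl-5-(2-oxo-1,3-oxazolidine-3-carbonyl)cyclohex-2-en-1-yl 3-methylbutanoate | CC(=O)[C@@H]1[C@@H](C(=O)N2CCOC2=O)[C@@H](O[Si](C)(C)C(C)(C)C)C(C)=C[C@H]1OC(=O)CC(C)C
F3 | step 4 | methyl (1R,2R,5R,6R)-6-acetyl-2-[(tert-butyldimethylsilyl)oxy]-3-methyl-5-[(3-methylbutanoyl)oxy]cyclohex-3-ene-1-carboxylate | CC(=O)[C@@H]1[C@@H](C(=O)OC)[C@@H](O[Si](C)(C)C(C)(C)C)C(C)=C[C@H]1OC(=O)CC(C)C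
F0 | step 6 | none | none
F4 | step 13 | (1S,2R,3R,4R,6S)-4-[(tert-butyldimethylsilyl)oxy]-6-[4-(diethoxyphosphoryl)-3-hydroxybut-1-en-2-yl]-2,3-dihydroxy-3-methylcyclohexyl 3-methylbutanoate | CCOP(=O)(OCC)CC(O)C(=C)[C@@H]1C[C@@H](O[Si](C)(C)C(C)(C)C)[C@](C)(O)[C@H](O)[C@H]1OC(=O)CC(C)C
F5 | step 13 | (1S,3S,4R,6S)-4-[(tert-butyldimethylsilyl)oxy]-6-[4-(diethoxyphosphoryl)-3-oxobut-1-en-2-yl]-3-hydroxy-3-methyl-2-oxocyclohexyl 3-methylbutanoate | CCOP(=O)(OCC)CC(=O)C(=C)[C@@H]1C[C@@H](O[Si](C)(C)C(C)(C)C)[C@](C)(O)C(=O)[C@H]1OC(=O)CC(C)C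
F6 | step 13 | 2-methyl-2-[(trimethylsilyl)peroxy]propanal | CC(C)(C=O)OO[Si](C)(C)C
F7 | step 13 | (1S,3S,4R,6S)-4-[(tert-butyldimethylsilyl)oxy]-3-hydroxy-3-methyl-6-{(4E)-6-methyl-3-oxo-6-[(trimethylsilyl)peroxy]hepta-1,4-dien-2-yl}-2-oxocyclohexyl 3-methylbutanoate | CC(C)(OO[Si](C)(C)C)/C=C/C(=O)C(=C)[C@@H]1C[C@@H](O[Si](C)(C)C(C)(C)C)[C@](C)(O)C(=O)[C@H]1OC(=O)CC(C)C
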